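**Plan**
1. Numbering used: ring A = C1, C2, C3, C4, C5, C10 (C1=C10 alkene; C4 carries CH3 and CO2Me). Ring B = C5 to C10 (C8 carries CH3; C9 carries CH3 and the chain C11 to C15 with its 13-methyl and the formate on C15).
2. Retrosynthetic cuts, in order: formate; C13–CH3 and C14–C15 (carboalumination of a C13≡C14 alkyne); ring A at C1–C2; C4–C5 (Claisen); C1–C10; C9–C11 (Michael); C8–CH3 (conjugate addition).
3. Forward: ring B is built first from 2-methylcyclohexenone, C1 is attached to C10 as CH2OH, a Claisen shift joins C4 to C5 and leaves C1 as an exocyclic methylene, ring A is closed last by bonding C2 to C1, and the chain is finished afterwards.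
4. Enabling feature: with C1–C2 cut, C1=C10 is an exocyclic methylene on ring B, and C10 lies between quaternary C9 (no hydrogen) and C5 (one hydrogen, shielded by quaternary C4). A C2 radical tethered through C3–C4–C5 can only add to the open CH2 (6-endo), and the C10 radical regains the alkene by losing hydrogen from C1.
5. Stereochemistry: C8 from a ligand-controlled copper-catalysed methyl addition; C9 by Michael addition anti to the C8 methyl; C5 and C4 together from a chair Claisen shift of a ring-locked ketene acetal on the ring B face anti to both methyls; the E alkene from syn-carboalumination.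

Key step: step 9

Remark: the phosphoramidite enantiomer in step 1 is taken to be the one that gives the 3R enolate.

Step 1
Reactants: 1 2-methylcyclohex-2-en-1-one
Product: 3 trimethyl{[(3R)-2,3-dimethylcyclohex-1-en-1-yl]oxy}silane, via dimethylaluminium enolate 2 (not isolated)
Conditions: Me3Al, copper thiophene-2-carboxylate Cu(O2CC4H3S) (cat.), biphenol-derived N,N-bis(1-phenylethyl)phosphoramidite (cat.), Et2O, −30 °C; then Me3SiOTf, −30 → 0 °C
Reagents that add atoms: trimethylaluminium C[Al](C)C; trimethylsilyl trifluoromethanesulfonate C[Si](C)(C)OS(=O)(=O)C(F)(F)F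
Why: Copper-catalysed asymmetric conjugate addition of Me3Al to the α-substituted enone should set C8 (R) under ligand control, and O-silylation of the aluminium enolate fixes the C9=C10 enolate regiochemistry.

Step 2
Reactants: 3 trimethyl{[(3R)-2,3-dimethylcyclohex-1-en-1-yl]oxy}silane; 4 acrylonitrile
Product: 6 3-[(1S,2R)-1,2-dimethyl-6-oxocyclohexyl]propanenitrile, via lithium enolate 5 (not isolated)
Conditions: MeLi, THF, 0 °C; then 4, −78 °C; aq. NH4Cl
Reagents that add atoms: none
Why: Si–O cleavage gives the tetrasubstituted lithium enolate regiospecifically, and its Michael addition to acrylonitrile should occur at C9 on the face anti to the pseudoaxial C8 methyl (A1,2 strain with the C9 methyl), so the cyanoethyl chain ends trans to the C8 methyl and C9 is S.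

Step 3
Reactants: 6 3-[(1S,2R)-1,2-dimethyl-6-oxocyclohexyl]propanenitrile
Product: 8 (5R,6S)-6-(2-cyanoethyl)-5,6-dimethylcyclohex-1-en-1-yl trifluoromethanesulfonate, via potassium enolate 7 (not isolated)
Conditions: KN(SiMe3)2, THF, −78 °C; PhNTf2, −78 → 0 °C; aq. NH4Cl
Reagents that add atoms: N-phenylbis(trifluoromethanesulfonimide) O=S(=O)(N(c1ccccc1)S(=O)(=O)C(F)(F)F)C(F)(F)F
Why: Enolate triflation: the ketone can only be deprotonated at C5 because C9 is quaternary and the nitrile α-CH2 is much less acidic, so the C5=C10 enol triflate should form as a single regioisomer.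

Step 4
Reactants: 8 (5R,6S)-6-(2-cyanoethyl)-5,6-dimethylcyclohex-1-en-1-yl trifluoromethanesulfonate
Product: 9 3-[(1S,6R)-2-(hydroxymethyl)-1,6-dimethylcyclohex-2-en-1-yl]propanenitrile
Conditions: Bu3SnCH2OH, Pd(PPh3)4 (cat.), LiCl, 1,4-dioxane, 100 °C
Reagents that add atoms: (tributylstannyl)methanol CCCC[Sn](CCCC)(CCCC)CO
Why: Stille coupling of an alkenyl triflate with the hydroxymethylstannane installs C1 on C10 as CH2OH through zerovalent palladium, and no stereocentre is touched.

Step 5
Reactants: 10 α-methyl-γ-butyrolactone (3-methyloxolan-2-one, racemic)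
Product: 12 2,2-diethoxy-3-methyloxolane, via lactonium tetrafluoroborate 11 (not isolated)
Conditions: Et3OBF4, CH2Cl2, 23 °C; then NaOEt, EtOH, 0 °C
Reagents that add atoms: triethyloxonium tetrafluoroborate CC[O+](CC)CC.F[B-](F)(F)F; sodium ethoxide CC[O-].[Na+]
Why: O-Ethylation of the lactone carbonyl and capture of the dialkoxycarbenium ion by ethoxide is the standard ortho ester synthesis, and the racemic α-centre is erased in step 6.

Step 6
Reactants: 9 3-[(1S,6R)-2-(hydroxymethyl)-1,6-dimethylcyclohex-2-en-1-yl]propanenitrile; 12 2,2-diethoxy-3-methyloxolane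
Product: 14 3-{(1S,3R,6R)-1,6-dimethyl-2-methylidene-3-[(3S)-3-methyl-2-oxooxolan-3-yl]cyclohexyl}propanenitrile, via cyclic ketene acetal 13 (not isolated)
Conditions: 12 (excess), propionic acid (cat.), xylene, 145 °C, EtOH distilled off
Reagents that add atoms: none
Why: Johnson–Claisen (ortho ester Claisen) rearrangement: alcohol exchange and loss of EtOH give ketene acetal 13, whose geometry is locked by the five-membered ring (CH3 syn to the allylic oxygen), and its chair [3,3] shift on the ring B face anti to the C8 and C9 methyls should form C4–C5, set C5 (R) and quaternary C4 (S) together and move the alkene to exocyclic C10=C1.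

Step 7
Reactants: 14 3-{(1S,3R,6R)-1,6-dimethyl-2-methylidene-3-[(3S)-3-methyl-2-oxooxolan-3-yl]cyclohexyl}propanenitrile
Product: 16 methyl (2S)-2-[(1R,3S,4R)-3-(2-cyanoethyl)-3,4-dimethyl-2-methylidenecyclohexyl]-2-methyl-4-(phenylselanyl)butanoate, via sodium carboxylate 15 (not isolated)
Conditions: NaSePh, DMF, 120 °C; then MeI, 23 °C
Reagents that add atoms: sodium benzeneselenolate [Na+].[Se-]c1ccccc1; iodomethane CI
Why: SN2 opening of the γ-lactone at the primary O–CH2 carbon (C2) by the soft selenolate, followed by O-methylation of the carboxylate, gives the methyl ester without touching quaternary C4 or the alkene.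

Step 8
Reactants: 16 methyl (2S)-2-[(1R,3S,4R)-3-(2-cyanoethyl)-3,4-dimethyl-2-methylidenecyclohexyl]-2-methyl-4-(phenylselanyl)butanoate
Product: 17 methyl (2S)-2-[(1R,3S,4R)-3-(2-cyanoethyl)-3,4-dimethyl-2-methylidenecyclohexyl]-4-iodo-2-methylbutanoate
Conditions: MeI, NaI (cat.), DMF, 60 °C
Reagents that add atoms: iodomethane CI
Why: Selenide-to-iodide exchange: Se-methylation gives a selenonium salt that iodide displaces at primary C2 (SN2), under neutral conditions that spare the acid-sensitive exocyclic alkene.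

Step 9
Reactants: 17 methyl (2S)-2-[(1R,3S,4R)-3-(2-cyanoethyl)-3,4-dimethyl-2-methylidenecyclohexyl]-4-iodo-2-methylbutanoate
Product: 18 methyl (1S,5S,6R,8aR)-5-(2-cyanoethyl)-1,5,6-trimethyl-1,2,3,5,6,7,8,8a-octahydronaphthalene-1-carboxylate
Conditions: Ph3SnCo(dmgH)2(pyridine) (15 mol %, dmgH = dimethylglyoximate monoanion), i-Pr2NEt, MeCN, blue LED, 23 °C
Reagents that add atoms: none
Why: Proposed new method: light-induced homolysis of the Co–Sn (later Co–C) bond gives divalent cobalt and, by iodine abstraction, the primary C2 radical, which adds to the CH2 terminus C1 of the exocyclic C1=C10 alkene and closes ring A in the 6-endo-trig mode; the tertiary C10 radical is then captured by divalent cobalt and loses a β-hydrogen from C1 (dehydrocobaltation), and i-Pr2NEt deprotonates the trivalent cobalt hydride to the monovalent cobalt that re-activates the iodide. The closest known reaction type is the cobaloxime-catalysed intramolecular alkyl-Heck cyclisation of unactivated alkyl iodides, established for 5-exo and 6-exo closures. No stereocentre is created: C1 and C10 are sp2 in 17 and in 18, and C4, C5, C8 and C9 are not involved. The step needs 6-endo over 5-exo addition, secured because exo attack would build a quaternary C10 between quaternary C9 and C5 and give a primary radical, whereas endo attack at the open CH2 gives a tertiary radical and is helped by the gem-disubstituted C4 in the tether. It also needs hydrogen loss toward C1 and not C5, secured because C9 has no hydrogen, C1 offers two exposed hydrogens and the single H5 is shielded by quaternary C4, in line with the preference of cobaloximes for the least hindered β-C–H bond.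

Step 10
Reactants: 18 methyl (1S,5S,6R,8aR)-5-(2-cyanoethyl)-1,5,6-trimethyl-1,2,3,5,6,7,8,8a-octahydronaphthalene-1-carboxylate
Product: 20 methyl (1S,5S,6R,8aR)-1,5,6-trimethyl-5-(3-oxopropyl)-1,2,3,5,6,7,8,8a-octahydronaphthalene-1-carboxylate, via N-aluminio imine 19 (not isolated)
Conditions: i-Bu2AlH, toluene, −78 °C; then 1 M HCl
Reagents that add atoms: water O
Why: Half-reduction of the nitrile to the N-aluminio imine and hydrolysis should give the aldehyde, while the methyl ester on quaternary C4 is too hindered to be reduced at −78 °C.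

Step 11
Reactants: 20 methyl (1S,5S,6R,8aR)-1,5,6-trimethyl-5-(3-oxopropyl)-1,2,3,5,6,7,8,8a-octahydronaphthalene-1-carboxylate
Product: 21 methyl (1S,5S,6R,8aR)-5-(but-3-yn-1-yl)-1,5,6-trimethyl-1,2,3,5,6,7,8,8a-octahydronaphthalene-1-carboxylate
Conditions: dimethyl (1-diazo-2-oxopropyl)phosphonate, K2CO3, MeOH, 23 °C
Reagents that add atoms: dimethyl (1-diazo-2-oxopropyl)phosphonate COP(=O)(OC)C(=[N+]=[N-])C(C)=O
Why: Ohira–Bestmann homologation converts the aldehyde into the terminal alkyne (adds C14) under mildly basic conditions that leave the hindered ester and the ring alkene alone.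

Step 12
Reactants: 21 methyl (1S,5S,6R,8aR)-5-(but-3-yn-1-yl)-1,5,6-trimethyl-1,2,3,5,6,7,8,8a-octahydronaphthalene-1-carboxylate
Product: 23 methyl (1S,5S,6R,8aR)-5-[(3E)-5-hydroxy-3-methylpent-3-en-1-yl]-1,5,6-trimethyl-1,2,3,5,6,7,8,8a-octahydronaphthalene-1-carboxylate, via alkenylalane 22 (not isolated)
Conditions: Me3Al, Cp2ZrCl2 (cat.), CH2Cl2, 23 °C; volatiles removed; n-BuLi, hexane–THF, −78 °C; (CH2O)n, 23 °C; 1 M HCl
Reagents that add atoms: trimethylaluminium C[Al](C)C; formaldehyde (as paraformaldehyde) C=O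
Why: Negishi zirconium-catalysed carboalumination adds CH3 to C13 and aluminium to C14 on the same side, and the derived alanate adds to formaldehyde with retention, so the C13=C14 alkene should be E.

Step 13
Reactants: 23 methyl (1S,5S,6R,8aR)-5-[(3E)-5-hydroxy-3-methylpent-3-en-1-yl]-1,5,6-trimethyl-1,2,3,5,6,7,8,8a-octahydronaphthalene-1-carboxylate
Product: 24 methyl (1S,5S,6R,8aR)-5-[(3E)-5-(formyloxy)-3-methylpent-3-en-1-yl]-1,5,6-trimethyl-1,2,3,5,6,7,8,8a-octahydronaphthalene-1-carboxylate
Conditions: acetic formic anhydride, pyridine, CH2Cl2, 0 °C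
Reagents that add atoms: acetic formic anhydride CC(=O)OC=O
Why: O-Formylation of the primary allylic alcohol by acyl transfer from the mixed anhydride (the formyl carbonyl is the more electrophilic) gives the formate without allylic transposition.

**Compound list**
1 | 2-methylcyclohex-2-en-1-one | CC1=CCCCC1=O | starting material
2 | dimethyl{[(3R)-2,3-dimethylcyclohex-1-en-1-yl]oxy}alumane | C[C@@H]1CCCC(O[Al](C)C)=C1C | intermediate
3 | trimethyl{[(3R)-2,3-dimethylcyclohex-1-en-1-yl]oxy}silane | C[C@@H]1CCCC(O[Si](C)(C)C)=C1C | intermediate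
4 | acrylonitrile | C=CC#N | starting material
5 | lithium (3R)-2,3-dimethylcyclohex-1-en-1-olate | C[C@@H]1CCCC(O[Li])=C1C | intermediate
6 | 3-[(1S,2R)-1,2-dimethyl-6-oxocyclohexyl]propanenitrile | N#CCC[C@]1(C)C(=O)CCC[C@H]1C | intermediate
7 | potassium (5R,6S)-6-(2-cyanoethyl)-5,6-dimethylcyclohex-1-en-1-olate | N#CCC[C@]1(C)C(O[K])=CCC[C@H]1C | intermediate
8 | (5R,6S)-6-(2-cyanoethyl)-5,6-dimethylcyclohex-1-en-1-yl trifluoromethanesulfonate | N#CCC[C@]1(C)C(OS(=O)(=O)C(F)(F)F)=CCC[C@H]1C | intermediate
9 | 3-[(1S,6R)-2-(hydroxymethyl)-1,6-dimethylcyclohex-2-en-1-yl]propanenitrile | N#CCC[C@]1(C)C(CO)=CCC[C@H]1C | intermediate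
10 | α-methyl-γ-butyrolactone (3-methyloxolan-2-one, racemic) | CC1CCOC1=O | starting material
11 | 2-ethoxy-3-methyl-4,5-dihydro-3H-furan-1-ium tetrafluoroborate | CCOC1=[O+]CCC1C.F[B-](F)(F)F | intermediate
12 | 2,2-diethoxy-3-methyloxolane (racemic) | CCOC1(OCC)OCCC1C | intermediate
13 | 3-[(1S,6R)-1,6-dimethyl-2-{[(3-methyl-4,5-dihydrofuran-2-yl)oxy]methyl}cyclohex-2-en-1-yl]propanenitrile | N#CCC[C@]1(C)C(COC2=C(C)CCO2)=CCC[C@H]1C | intermediate
14 | 3-{(1S,3R,6R)-1,6-dimethyl-2-methylidene-3-[(3S)-3-methyl-2-oxooxolan-3-yl]cyclohexyl}propanenitrile | N#CCC[C@]1(C)C(=C)[C@H]([C@]2(C)CCOC2=O)CC[C@H]1C | intermediate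
15 | sodium (2S)-2-[(1R,3S,4R)-3-(2-cyanoethyl)-3,4-dimethyl-2-methylidenecyclohexyl]-2-methyl-4-(phenylselanyl)butanoate | N#CCC[C@]1(C)C(=C)[C@H]([C@](C)(CC[Se]c2ccccc2)C(=O)[O-])CC[C@H]1C.[Na+] | intermediate
16 | methyl (2S)-2-[(1R,3S,4R)-3-(2-cyanoethyl)-3,4-dimethyl-2-methylidenecyclohexyl]-2-methyl-4-(phenylselanyl)butanoate | N#CCC[C@]1(C)C(=C)[C@H]([C@](C)(CC[Se]c2ccccc2)C(=O)OC)CC[C@H]1C | intermediate
17 | methyl (2S)-2-[(1R,3S,4R)-3-(2-cyanoethyl)-3,4-dimethyl-2-methylidenecyclohexyl]-4-iodo-2-methylbutanoate | N#CCC[C@]1(C)C(=C)[C@H]([C@](C)(CCI)C(=O)OC)CC[C@H]1C | intermediate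
18 | methyl (1S,5S,6R,8aR)-5-(2-cyanoethyl)-1,5,6-trimethyl-1,2,3,5,6,7,8,8a-octahydronaphthalene-1-carboxylate | COC(=O)[C@@]1(C)CCC=C2[C@H]1CC[C@@H](C)[C@]2(C)CCC#N | intermediate
19 | methyl (1S,5S,6R,8aR)-5-{3-[bis(2-methylpropyl)alumanylimino]propyl}-1,5,6-trimethyl-1,2,3,5,6,7,8,8a-octahydronaphthalene-1-carboxylate | COC(=O)[C@@]1(C)CCC=C2[C@H]1CC[C@@H](C)[C@]2(C)CCC=N[Al](CC(C)C)CC(C)C | intermediate
20 | methyl (1S,5S,6R,8aR)-1,5,6-trimethyl-5-(3-oxopropyl)-1,2,3,5,6,7,8,8a-octahydronaphthalene-1-carboxylate | COC(=O)[C@@]1(C)CCC=C2[C@H]1CC[C@@H](C)[C@]2(C)CCC=O | intermediate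
21 | methyl (1S,5S,6R,8aR)-5-(but-3-yn-1-yl)-1,5,6-trimethyl-1,2,3,5,6,7,8,8a-octahydronaphthalene-1-carboxylate | COC(=O)[C@@]1(C)CCC=C2[C@H]1CC[C@@H](C)[C@]2(C)CCC#C | intermediate
22 | methyl (1S,5S,6R,8aR)-5-[(3E)-4-(dimethylalumanyl)-3-methylbut-3-en-1-yl]-1,5,6-trimethyl-1,2,3,5,6,7,8,8a-octahydronaphthalene-1-carboxylate | COC(=O)[C@@]1(C)CCC=C2[C@H]1CC[C@@H](C)[C@]2(C)CC/C(C)=C/[Al](C)C | intermediate
23 | methyl (1S,5S,6R,8aR)-5-[(3E)-5-hydroxy-3-methylpent-3-en-1-yl]-1,5,6-trimethyl-1,2,3,5,6,7,8,8a-octahydronaphthalene-1-carboxylate | COC(=O)[C@@]1(C)CCC=C2[C@H]1CC[C@@H](C)[C@]2(C)CC/C(C)=C/CO | intermediate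
24 | methyl (1S,5S,6R,8aR)-5-[(3E)-5-(formyloxy)-3-methylpent-3-en-1-yl]-1,5,6-trimethyl-1,2,3,5,6,7,8,8a-octahydronaphthalene-1-carboxylate | COC(=O)[C@@]1(C)CCC=C2[C@H]1CC[C@@H](C)[C@]2(C)CC/C(C)=C/COC=O | target

**Totals**
Total step count: 13. Longest linear sequence: 12 steps (steps 1 to 4 and 6 to 13, from 1); step 5 prepares fragment 12 from 10.

**Steps most likely to fail**

Step 9 (proposed new method). The C2 radical may be reduced or may take a hydrogen from C6 (1,5-transfer) before it cyclises, or the cobalt may remove H5 so that the alkene ends at C5=C10. The fallback uses known chemistry, sets out from 17 and comes back at 18. Displacement of the primary iodide of 17 with lithium divinylcuprate (CH2=CH)2CuLi (THF, −40 °C) should give methyl (2S)-2-[(1R,3S,4R)-3-(2-cyanoethyl)-3,4-dimethyl-2-methylidenecyclohexyl]-2-methylhex-5-enoate F1. Ring-closing metathesis of F1 with the second-generation Grubbs catalyst RuCl2(H2IMes)(PCy3)(=CHPh) (toluene, 80 °C) would close ring A by forming the C1=C10 double bond. The old exocyclic CH2 and the vinyl CH2 leave as ethene, which returns 18.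

Step 6. Alcohol exchange and rearrangement may be slow at the congested C5/C9 region, so that decomposition competes at 145 °C, and facial discrimination at C5 may be insufficient at that temperature. The fallback sets out from 9 and comes back at 14. Esterification of 9 with (2S)-4-[(tert-butyldimethylsilyl)oxy]-2-methylbutanoic acid (DCC, DMAP, CH2Cl2) should give [(5R,6S)-6-(2-cyanoethyl)-5,6-dimethylcyclohex-1-en-1-yl]methyl (2S)-4-[(tert-butyldimethylsilyl)oxy]-2-methylbutanoate F2. A low-temperature Ireland–Claisen rearrangement follows (chiral lithium amide matched to the α-stereocentre so that C3 lies syn to the silyloxy group of the ketene acetal, Me3SiCl, THF, −78 → 23 °C). It should give (2S)-4-[(tert-butyldimethylsilyl)oxy]-2-[(1R,3S,4R)-3-(2-cyanoethyl)-3,4-dimethyl-2-methylidenecyclohexyl]-2-methylbutanoic acid F3. Bu4NF then removes the silyl group and the γ-hydroxy acid lactonises (TsOH, cat.) to 14.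

Step 2. Acrylonitrile may polymerise anionically, started by the lithium enolate or by the α-cyano carbanion, and proton transfer may scramble the enolate. The fallback sets out from 3 and comes back at 6. Hydrolysis of 3 (1 M HCl, THF) gives (3R)-2,3-dimethylcyclohexan-1-one F4 as a mixture at C2. Condensation with (S)-1-phenylethanamine (toluene, water removed) gives (1S)-N-[(3R)-2,3-dimethylcyclohexylidene]-1-phenylethanamine F5. Its secondary enamine tautomer should add to acrylonitrile at the more substituted α-carbon under neutral conditions (Michael addition of a chiral imine, anti to the C8 methyl). Hydrolysis with aqueous acetic acid returns 6.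

**Further compounds**
F1 | step 9 | methyl (2S)-2-[(1R,3S,4R)-3-(2-cyanoethyl)-3,4-dimethyl-2-methylidenecyclohexyl]-2-methylhex-5-enoate | N#CCC[C@]1(C)C(=C)[C@H]([C@](C)(CCC=C)C(=O)OC)CC[C@H]1C
F2 | step 6 | [(5R,6S)-6-(2-cyanoethyl)-5,6-dimethylcyclohex-1-en-1-yl]methyl (2S)-4-[(tert-butyldimethylsilyl)oxy]-2-methylbutanoate | N#CCC[C@]1(C)C(COC(=O)[C@@H](C)CCO[Si](C)(C)C(C)(C)C)=CCC[C@H]1C
F3 | step 6 | (2S)-4-[(tert-butyldimethylsilyl)oxy]-2-[(1R,3S,4R)-3-(2-cyanoethyl)-3,4-dimethyl-2-methylidenecyclohexyl]-2-methylbutanoic acid | N#CCC[C@]1(C)C(=C)[C@H]([C@](C)(CCO[Si](C)(C)C(C)(C)C)C(=O)O)CC[C@H]1C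
F4 | step 2 | (3R)-2,3-dimethylcyclohexan-1-one (both C2 epimers) | CC1C(=O)CCC[C@H]1C
F5 | step 2 | (1S)-N-[(3R)-2,3-dimethylcyclohexylidene]-1-phenylethanamine | C[C@H](N=C1CCC[C@@H](C)C1C)c1ccccc1
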